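**Plan**

- Retrosynthesis (cyclohexane-1,3-dione numbering: C2 acyl, C4 hydroxyl): cut first the exocyclic C2–acyl bond, then ring bonds C4–C5 and C1–C2 together, and in the hexadecadienoyl chain the C12=C13 alkene.
- The two ring cuts are possible because C4 is α to ketone C3 and, through C5–C6, 1,5 to carbonyl C1, while C2 lies between C1 and C3. The six-membered ring is therefore at once a Michael adduct (C4–C5) and a Claisen product (C1–C2) of an O-protected hydroxyacetone and an acrylate.
- Forward: the chain acid is made by Wittig olefination; the oxygenated ring arises in one operation by Michael–Claisen annulation, with a THP group as helper on the C4 oxygen; the chain is joined at C2 by O-acylation and O-to-C acyl shift; the THP group is then removed.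
- Stereochemistry: 12Z from the lithium-free Wittig reaction, 14E from (E)-crotonaldehyde. C4 is formed racemic in the annulation, and the 4S enantiomer is obtained by lipase-catalysed kinetic resolution of the final alcohol.

Key step: step 4

Remark: the 2-acyl-1,3-diones are drawn as the enol tautomer of the target SMILES; THP-bearing compounds are racemic mixtures of acetal epimers and carry no stereo label at those centres.

**Route**

Step 1
Reactants: 1 12-bromododecanoic acid
Product: 2 (11-carboxyundecyl)triphenylphosphonium bromide
Conditions: PPh3 (1.1 equiv), MeCN, reflux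
Reagents that add atoms: triphenylphosphine, c1ccc(cc1)P(c1ccccc1)c1ccccc1
Why: SN2 quaternisation of the primary bromide by the phosphine (phosphonium salt formation) should proceed cleanly with the free acid, as it does for shorter carboxyalkyl phosphonium salts.

Step 2
Reactants: 2 (11-carboxyundecyl)triphenylphosphonium bromide; 3 (2E)-but-2-enal
Product: 5 (12Z,14E)-hexadeca-12,14-dienoic acid, via phosphonium ylide 4 (not isolated)
Conditions: NaN(SiMe3)2 (2.1 equiv), THF, −78 to 0 °C; then 3, −78 °C to rt; 1 M HCl; AgNO3–SiO2 chromatography
Reagents that add atoms: none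
Why: Wittig olefination of the non-stabilised ylide under lithium-free conditions should give the new C12=C13 bond Z through the kinetically preferred cis-oxaphosphetane, while the E geometry of C14=C15 is carried over unchanged from 3.

Step 3
Reactants: 6 hydroxyacetone (1-hydroxypropan-2-one)
Product: 7 1-(tetrahydro-2H-pyran-2-yloxy)propan-2-one
Conditions: 3,4-dihydro-2H-pyran (1.2 equiv), PPTS (2 mol %), CH2Cl2, 0 °C to rt
Reagents that add atoms: 3,4-dihydro-2H-pyran, C1=COCCC1
Why: acid-catalysed addition of the alcohol to the enol ether (tetrahydropyranylation) gives an acetal that should survive KOtBu and DCC/DMAP and can later be removed under mild acid that spares the diene.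

Step 4
Reactants: 7 1-(tetrahydro-2H-pyran-2-yloxy)propan-2-one; 8 methyl acrylate
Product: 10 rac-4-(tetrahydro-2H-pyran-2-yloxy)cyclohexane-1,3-dione, via keto ester 9 (not isolated)
Conditions: KOtBu (2.0 equiv), THF, −10 °C, 7 in excess (1.3 equiv), 8 added slowly; then rt; AcOH quench to about pH 5
Reagents that add atoms: none
Why: KOtBu equilibrates the enolates of 7, and the more stabilised, oxygen-substituted enolate adds through the OTHP-bearing carbon to the β-carbon of 8 (Michael addition, ring bond C4–C5), giving keto ester 9 after proton transfer. The methyl-ketone enolate of 9 then attacks the ester carbonyl and expels methoxide (intramolecular Claisen, i.e. Dieckmann-type condensation, ring bond C1–C2), and the irreversible deprotonation of the resulting vinylogous acid pulls both reversible steps forward. The closest known reaction type is the consecutive Michael–Claisen process of substituted acetones with acrylates, which gives 4-substituted cyclohexane-1,3-diones. The six-membered ring closes in a 6-(enolendo)-exo-trig mode. The new stereocentre C4 is formed without control (racemic at C4, both acetal epimers), which is accepted because its configuration is fixed by the resolution in step 7. The step needs regioselectivity (Michael addition at the oxygenated carbon, Claisen closure from the methyl group) and mono-addition; the acidifying alkoxy group of 7, thermodynamic enolate control, the excess of 7 and the slow addition of 8 at low temperature should secure them.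

Step 5
Reactants: 10 rac-4-(tetrahydro-2H-pyran-2-yloxy)cyclohexane-1,3-dione; 5 (12Z,14E)-hexadeca-12,14-dienoic acid
Product: 12 rac-2-[(12Z,14E)-hexadeca-12,14-dienoyl]-4-(tetrahydro-2H-pyran-2-yloxy)cyclohexane-1,3-dione, via enol ester 11 (not isolated)
Conditions: DCC (1.2 equiv), DMAP (0.3 equiv), CH2Cl2, 0 °C to rt
Reagents that add atoms: none
Why: Steglich-type O-acylation gives enol ester 11, which DMAP should convert by O-to-C acyl migration (Fries-type shift through the N-acylpyridinium/enolate ion pair) into the more stable, internally hydrogen-bonded 2-acyl-1,3-dione, both regioisomeric enol esters converging on the same product.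

Step 6
Reactants: 12 rac-2-[(12Z,14E)-hexadeca-12,14-dienoyl]-4-(tetrahydro-2H-pyran-2-yloxy)cyclohexane-1,3-dione
Product: 13 rac-2-[(12Z,14E)-hexadeca-12,14-dienoyl]-4-hydroxycyclohexane-1,3-dione
Conditions: PPTS (0.2 equiv), MeOH, 40 °C
Reagents that add atoms: none
Why: acid-catalysed transacetalisation of the THP ether to methanol should free the secondary alcohol without touching the acid-tolerant triketone or the Z,E-diene.

Step 7
Reactants: 13 rac-2-[(12Z,14E)-hexadeca-12,14-dienoyl]-4-hydroxycyclohexane-1,3-dione
Product: 14 (4S)-2-[(12Z,14E)-hexadeca-12,14-dienoyl]-4-hydroxycyclohexane-1,3-dione (CNP0144157.1)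
Conditions: Candida antarctica lipase B (immobilised), vinyl acetate (3 equiv), tBuOMe, 30 °C, stopped just past half conversion (chiral HPLC control); chromatography
Reagents that add atoms: none
Why: lipase-catalysed transesterification (enzymatic kinetic resolution) should acetylate the 4R alcohol faster, as expected from the empirical rule for secondary alcohols with the acylated carbonyl side as the large group and by analogy with cyclic α-hydroxy ketones, so that the 4S alcohol is left unreacted and the C4 stereocentre of the target is thereby fixed.

**Compound list**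

1 | 12-bromododecanoic acid | OC(=O)CCCCCCCCCCCBr | starting material
2 | (11-carboxyundecyl)triphenylphosphonium bromide | OC(=O)CCCCCCCCCCC[P+](c1ccccc1)(c1ccccc1)c1ccccc1.[Br-] | intermediate
3 | (2E)-but-2-enal (crotonaldehyde) | C/C=C/C=O | starting material
4 | sodium 12-(triphenylphosphoranylidene)dodecanoate (ylide, not isolated) | [Na+].[O-]C(=O)CCCCCCCCCC[CH-][P+](c1ccccc1)(c1ccccc1)c1ccccc1 | intermediate
5 | (12Z,14E)-hexadeca-12,14-dienoic acid | C/C=C/C=C\CCCCCCCCCCC(=O)O | intermediate
6 | hydroxyacetone (1-hydroxypropan-2-one) | CC(=O)CO | starting material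
7 | 1-(tetrahydro-2H-pyran-2-yloxy)propan-2-one (racemic) | CC(=O)COC1CCCCO1 | intermediate
8 | methyl acrylate | C=CC(=O)OC | starting material
9 | methyl 5-oxo-4-(tetrahydro-2H-pyran-2-yloxy)hexanoate (racemic, acetal epimers; not isolated) | CC(=O)C(OC1CCCCO1)CCC(=O)OC | intermediate
10 | rac-4-(tetrahydro-2H-pyran-2-yloxy)cyclohexane-1,3-dione (acetal epimers) | O=C1CC(=O)C(OC2CCCCO2)CC1 | intermediate
11 | 3-oxo-4-(tetrahydro-2H-pyran-2-yloxy)cyclohex-1-en-1-yl (12Z,14E)-hexadeca-12,14-dienoate (racemic; formed together with its regioisomeric enol ester; not isolated) | C/C=C/C=C\CCCCCCCCCCC(=O)OC1=CC(=O)C(OC2CCCCO2)CC1 | intermediate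
12 | rac-2-[(12Z,14E)-hexadeca-12,14-dienoyl]-4-(tetrahydro-2H-pyran-2-yloxy)cyclohexane-1,3-dione (enol form, acetal epimers) | C/C=C/C=C\CCCCCCCCCCC(=O)C1=C(O)CCC(OC2CCCCO2)C1=O | intermediate
13 | rac-2-[(12Z,14E)-hexadeca-12,14-dienoyl]-4-hydroxycyclohexane-1,3-dione (enol form) | C/C=C/C=C\CCCCCCCCCCC(=O)C1=C(O)CCC(O)C1=O | intermediate
14 | (4S)-2-[(12Z,14E)-hexadeca-12,14-dienoyl]-4-hydroxycyclohexane-1,3-dione (enol form) | C/C=C/C=C\CCCCCCCCCCC(=O)C1=C(O)CC[C@H](O)C1=O | target

**Step count and risks**

Total step count: 7. Longest linear sequence: 5 steps (steps 3, 4, 5, 6, 7 from 6; equally steps 1, 2, 5, 6, 7 from 1).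

Steps most likely to fail:

1. Step 4. The Michael addition may run through the methyl carbon instead of the oxygenated carbon, a second acrylate may add, or the acrylate may oligomerise under the base. Fallback, setting out from 7 and coming back at 10: the regiochemistry is fixed in a separate, purifiable intermediate and the two bonds are made in two operations. Ketone 7 is converted with Me3SiCl, NaI and Et3N in MeCN into its more substituted enol silane, trimethyl{[(1Z)-1-(tetrahydro-2H-pyran-2-yloxy)prop-1-en-2-yl]oxy}silane F1. F1 is added to 8 under fluoride catalysis (Bu4NF, THF, −78 °C; Mukaiyama–Michael type) to give keto ester 9, now isolated. 9 is then cyclised under kinetic conditions (LiN(iPr)2, 2.2 equiv, THF, −78 to 0 °C), where only the methyl group should be deprotonated, to give 10.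

2. Step 7. The lipase may discriminate the enantiomers poorly or turn over slowly on the acidic, internally chelated triketone; in any case at most half of 13 can become 14. Fallback, setting out from 13 and coming back at 14: covalent resolution in place of the enzyme. 13 is esterified with (S)-2-methoxy-2-phenylacetic acid (EDC·HCl, DMAP cat., CH2Cl2, 0 °C) to the diastereomeric esters, the (4S)-ester (4S)-2-[(12Z,14E)-hexadeca-12,14-dienoyl]-1,3-dioxocyclohexan-4-yl (S)-2-methoxy-2-phenylacetate F2 and its (4R)-epimer F3. These are separated by chromatography or preparative HPLC, and F2 is cleaved with K2CO3 in MeOH at 0 °C to give 14.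

3. Step 2. The olefination may be incompletely Z-selective, and the conjugated diene may isomerise during work-up and purification, so that the 12E isomer is carried on. Fallback, setting out from 1 and coming back at 5: the diene is assembled by stereoretentive cross-coupling. Bromide 1 is oxidised (DMSO, NaHCO3, 110 °C; Kornblum oxidation) to 12-oxododecanoic acid F4. Stork–Zhao olefination (Ph3PCH2I iodide, NaN(SiMe3)2, THF/HMPA, −78 °C) converts F4 into (12Z)-13-iodotridec-12-enoic acid F5. Suzuki–Miyaura coupling of F5 with (E)-prop-1-en-1-ylboronic acid (Pd(PPh3)4, aqueous K2CO3, THF) should give 5 with both alkene geometries retained.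

Further compounds
F1 | step 4 | trimethyl{[(1Z)-1-(tetrahydro-2H-pyran-2-yloxy)prop-1-en-2-yl]oxy}silane | C/C(O[Si](C)(C)C)=C/OC1CCCCO1
F2 | step 7 | (4S)-2-[(12Z,14E)-hexadeca-12,14-dienoyl]-1,3-dioxocyclohexan-4-yl (S)-2-methoxy-2-phenylacetate | C/C=C/C=C\CCCCCCCCCCC(=O)C1=C(O)CC[C@H](OC(=O)[C@@H](OC)c2ccccc2)C1=O
F3 | step 7 | (4R)-2-[(12Z,14E)-hexadeca-12,14-dienoyl]-1,3-dioxocyclohexan-4-yl (S)-2-methoxy-2-phenylacetate | C/C=C/C=C\CCCCCCCCCCC(=O)C1=C(O)CC[C@@H](OC(=O)[C@@H](OC)c2ccccc2)C1=O
F4 | step 2 | 12-oxododecanoic acid | O=CCCCCCCCCCCC(=O)O
F5 | step 2 | (12Z)-13-iodotridec-12-enoic acid | I/C=C\CCCCCCCCCCC(=O)O
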